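Ring A (C1 carboxyl, C2–OH, C3–H, C4–OH, C5–O-aryl, C6 pentyl) is cut into a four-carbon diene and a two-carbon alkyne. C2, C3, C4 and C5 with their three oxygens come from the bis-enol ether of a 4-aryloxycyclohexane-1,3-dione; C1 and C6 come from benzyl oct-2-ynoate. One heating operation forms the C5–C6 and C1–C2 bonds by cycloaddition and then expels ethylene, which delivers the fully substituted benzene ring with every substituent in place. The precursor is a 1-aryloxy-2-silyloxy-4-benzyloxycyclohexa-1,3-diene that already carries ring B through the ether oxygen, with the pentanoyl group masked as a dioxolane.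

Key step: step 11

Remark: the target is achiral; the stereocentres of 12, 13 and 17 are formed as racemates and vanish on enolisation or aromatisation, and 3,5-dimethoxybenzonitrile, cyclohexane-1,3-dione and oct-2-ynoic acid are taken as commercial.

Step 1
Reactants: 1 3,5-dimethoxybenzonitrile
Product: 3 1-(3,5-dimethoxyphenyl)pentan-1-one, via chloromagnesium ketimine 2 (not isolated)
Conditions: n-BuMgCl, THF, 0 °C → reflux; then 2 M HCl, rt
Reagents that add atoms: n-butylmagnesium chloride CCCC[Mg]Cl; water O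
Why: Addition of the Grignard reagent to the aryl nitrile stops at the N-magnesio ketimine 2, which cannot add a second equivalent and is hydrolysed to the ketone by aqueous acid (nitrile–Grignard ketone synthesis).

Step 2
Reactants: 3 1-(3,5-dimethoxyphenyl)pentan-1-one
Product: 4 1-(2-iodo-3,5-dimethoxyphenyl)pentan-1-one
Conditions: NIS, CF3CO2H (cat.), MeCN, rt, dark
Reagents that add atoms: N-iodosuccinimide O=C1CCC(=O)N1I
Why: Electrophilic aromatic iodination by acid-activated N-iodosuccinimide should go para to one methoxy group and ortho to the other, at C2 of the ring, as is general for 3,5-dimethoxyaryl carbonyl compounds, the position between the two methoxy groups being the slower one.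

Step 3
Reactants: 4 1-(2-iodo-3,5-dimethoxyphenyl)pentan-1-one
Product: 5 methyl 2,4-dimethoxy-6-pentanoylbenzoate
Conditions: CO (1 atm), Pd(dppf)Cl2 (5 mol%), Et3N, MeOH/DMF, 80 °C
Reagents that add atoms: carbon monoxide [C-]#[O+]; methanol CO
Why: Palladium-catalysed methoxycarbonylation proceeds by oxidative addition of the aryl iodide to zerovalent palladium, CO insertion and methanolysis of the acylpalladium species, with methanol in large excess so that it outruns attack by the neighbouring ketone enol.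

Step 4
Reactants: 5 methyl 2,4-dimethoxy-6-pentanoylbenzoate
Product: 7 methyl 2-hydroxy-4-methoxy-6-pentanoylbenzoate, via aryloxydichloroborane 6 (not isolated)
Conditions: BCl3, CH2Cl2, −78 → 0 °C; then H2O
Reagents that add atoms: none
Why: BCl3 chelates between the ester carbonyl and the ortho methoxy oxygen and so cleaves only that methyl ether (chelation-controlled Lewis acid demethylation), the methoxy group para to the ester and the unchelated ketone being left alone.

Step 5
Reactants: 7 methyl 2-hydroxy-4-methoxy-6-pentanoylbenzoate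
Product: 8 methyl 2-(2-butyl-1,3-dioxolan-2-yl)-6-hydroxy-4-methoxybenzoate
Conditions: HOCH2CH2OH, HC(OEt)3, TsOH·H2O (cat.), toluene, 40 °C
Reagents that add atoms: ethylene glycol OCCO
Why: Acid-catalysed ketalisation with the orthoester as water scavenger protects the only enolisable ketone under mild conditions that disfavour equilibration to a phthalide pseudo ester; the hydroxyl and methoxy groups are meta to the ketal carbon, so they do not labilise the dioxolane.

Step 6
Reactants: 9 cyclohexane-1,3-dione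
Product: 10 3-(benzyloxy)cyclohex-2-en-1-one
Conditions: BnOH, TsOH·H2O (cat.), toluene, reflux, Dean–Stark
Reagents that add atoms: benzyl alcohol OCc1ccccc1
Why: Acid-catalysed condensation of the enolised 1,3-diketone with benzyl alcohol under azeotropic removal of water gives the vinylogous benzyl ester (enol etherification).

Step 7
Reactants: 10 3-(benzyloxy)cyclohex-2-en-1-one
Product: 12 6-bromo-3-(benzyloxy)cyclohex-2-en-1-one (racemic), via silyl dienol ether 11 (not isolated)
Conditions: LDA, THF, −78 °C; Me3SiCl; then NBS, THF, −78 → 0 °C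
Reagents that add atoms: N-bromosuccinimide O=C1CCC(=O)N1Br
Why: LDA deprotonates a 3-alkoxycyclohexenone kinetically at C6 (Stork–Danheiser regiochemistry), and the derived cross-conjugated silyl dienol ether 11 is brominated by NBS at that carbon (α-halogenation of a silyl enol ether), which avoids the polybromination seen with free enolates; the new stereocentre is racemic.

Step 8
Reactants: 12 6-bromo-3-(benzyloxy)cyclohex-2-en-1-one; 8 methyl 2-(2-butyl-1,3-dioxolan-2-yl)-6-hydroxy-4-methoxybenzoate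
Product: 13 methyl 2-{[4-(benzyloxy)-2-oxocyclohex-3-en-1-yl]oxy}-6-(2-butyl-1,3-dioxolan-2-yl)-4-methoxybenzoate (racemic)
Conditions: K2CO3, DMF, 0 °C → rt
Reagents that add atoms: none
Why: Williamson-type SN2 displacement of the α-bromo ketone, whose carbonyl group accelerates substitution, by the weakly basic phenoxide of 8 should outrun E2 elimination at room temperature; the stereocentre is racemic and is erased in step 9.

Step 9
Reactants: 13 methyl 2-{[4-(benzyloxy)-2-oxocyclohex-3-en-1-yl]oxy}-6-(2-butyl-1,3-dioxolan-2-yl)-4-methoxybenzoate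
Product: 14 methyl 2-{[4-(benzyloxy)-2-(tert-butyldimethylsilyloxy)cyclohexa-1,3-dien-1-yl]oxy}-6-(2-butyl-1,3-dioxolan-2-yl)-4-methoxybenzoate
Conditions: LDA, THF, −78 °C; t-BuMe2SiOTf, −78 → −40 °C; Et3N
Reagents that add atoms: tert-butyldimethylsilyl trifluoromethanesulfonate CC(C)(C)[Si](C)(C)OS(=O)(=O)C(F)(F)F
Why: Kinetic deprotonation of the only remaining α′-hydrogen, which the aryloxy group acidifies further, and O-silylation give the cross-conjugated 2-silyloxy diene; the dioxolane leaves no second enolisable ketone, the twisted di-ortho-substituted methyl ester resists Claisen-type attack at −78 °C, and the tert-butyldimethylsilyl group is chosen so that the diene can be purified and survives prolonged heating.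

Step 10
Reactants: 15 oct-2-ynoic acid
Product: 16 benzyl oct-2-ynoate
Conditions: BnBr, K2CO3, DMF, rt
Reagents that add atoms: benzyl bromide BrCc1ccccc1
Why: SN2 O-alkylation of the potassium carboxylate with benzyl bromide gives the ester whose benzyl group will leave in the same hydrogenolysis as the ring A benzyl ether.

Step 11
Reactants: 14 methyl 2-{[4-(benzyloxy)-2-(tert-butyldimethylsilyloxy)cyclohexa-1,3-dien-1-yl]oxy}-6-(2-butyl-1,3-dioxolan-2-yl)-4-methoxybenzoate; 16 benzyl oct-2-ynoate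
Product: 19 benzyl 2-(benzyloxy)-5-[3-(2-butyl-1,3-dioxolan-2-yl)-5-methoxy-2-(methoxycarbonyl)phenoxy]-4-hydroxy-6-pentylbenzoate, via bicyclo[2.2.2]octadiene adduct 17 (not isolated), via silyl ether 18 (not isolated)
Conditions: 16 (4 equiv), BHT (cat.), mesitylene, 170 °C, sealed tube; then Bu4NF, AcOH, THF, 0 °C
Reagents that add atoms: none
Why: The electron-rich diene 14, its HOMO raised by the silyloxy and benzyloxy donors, adds thermally to the electron-poor triple bond of 16 in a concerted, asynchronous [4+2] cycloaddition to give bicyclo[2.2.2]octadiene 17, which under the same heating loses its saturated two-carbon bridge as ethylene in a retro-[4+2] step to give arene 18 (Alder–Rickert reaction, the known route from silyloxy and alkoxy cyclohexa-1,3-dienes and alkynoates to resorcinol derivatives). Ring A is closed by the intermolecular cycloaddition, which joins both diene termini to the two alkyne carbons in one suprafacial event, and is made aromatic by the cycloreversion; no leaving group is involved, so the aryloxy group on the diene terminus cannot be lost. No stereocentre remains, because the two bridgehead centres of racemic 17 vanish on aromatisation. The selectivity needed is regiochemical: the silyloxy and benzyloxy donors both place the largest HOMO coefficient on the aryloxy-bearing terminus, which therefore bonds to the pentyl-bearing β-carbon of the ynoate, so that the pentyl group ends up next to the diaryl ether oxygen and the ester next to the benzyloxy group. That terminus is fully substituted, hence the high temperature, the excess of 16 and the robust silyl group; buffered fluoride in the work-up then frees the C4 phenol without touching the esters or the dioxolane.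

Step 12
Reactants: 19 benzyl 2-(benzyloxy)-5-[3-(2-butyl-1,3-dioxolan-2-yl)-5-methoxy-2-(methoxycarbonyl)phenoxy]-4-hydroxy-6-pentylbenzoate
Product: 20 5-[3-(2-butyl-1,3-dioxolan-2-yl)-5-methoxy-2-(methoxycarbonyl)phenoxy]-2,4-dihydroxy-6-pentylbenzoic acid
Conditions: H2 (1 atm), Pd/C (10 wt%), EtOAc, rt
Reagents that add atoms: none
Why: Hydrogenolysis of the two benzylic C–O bonds over Pd/C under neutral conditions frees the C2 phenol and the C1 carboxylic acid, while the dioxolane keeps the aryl ketone from being reduced and the diaryl ether, methyl ester and arenes are inert.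

Step 13
Reactants: 20 5-[3-(2-butyl-1,3-dioxolan-2-yl)-5-methoxy-2-(methoxycarbonyl)phenoxy]-2,4-dihydroxy-6-pentylbenzoic acid
Product: 21 2,4-dihydroxy-5-[5-methoxy-2-(methoxycarbonyl)-3-pentanoylphenoxy]-6-pentylbenzoic acid
Conditions: 1 M HCl, THF, rt
Reagents that add atoms: water O
Why: Acid-catalysed hydrolysis of the dioxolane, helped by the neighbouring ester carbonyl, should go at room temperature, which keeps the electron-rich 2,4-dihydroxybenzoic acid away from the heat that would cause protodecarboxylation.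

Compound list
1 | 3,5-dimethoxybenzonitrile | N#Cc1cc(OC)cc(OC)c1 | starting material
2 | N-(chloromagnesio) imine of 1-(3,5-dimethoxyphenyl)pentan-1-one | CCCCC(=N[Mg]Cl)c1cc(OC)cc(OC)c1 | intermediate (not isolated)
3 | 1-(3,5-dimethoxyphenyl)pentan-1-one | CCCCC(=O)c1cc(OC)cc(OC)c1 | intermediate
4 | 1-(2-iodo-3,5-dimethoxyphenyl)pentan-1-one | CCCCC(=O)c1cc(OC)cc(OC)c1I | intermediate
5 | methyl 2,4-dimethoxy-6-pentanoylbenzoate | CCCCC(=O)c1cc(OC)cc(OC)c1C(=O)OC | intermediate
6 | methyl 2-[(dichloroboranyl)oxy]-4-methoxy-6-pentanoylbenzoate | CCCCC(=O)c1cc(OC)cc(OB(Cl)Cl)c1C(=O)OC | intermediate (not isolated)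
7 | methyl 2-hydroxy-4-methoxy-6-pentanoylbenzoate | CCCCC(=O)c1cc(OC)cc(O)c1C(=O)OC | intermediate
8 | methyl 2-(2-butyl-1,3-dioxolan-2-yl)-6-hydroxy-4-methoxybenzoate | CCCCC1(OCCO1)c1cc(OC)cc(O)c1C(=O)OC | intermediate
9 | cyclohexane-1,3-dione | O=C1CCCC(=O)C1 | starting material
10 | 3-(benzyloxy)cyclohex-2-en-1-one | O=C1C=C(OCc2ccccc2)CCC1 | intermediate
11 | 1-(benzyloxy)-3-(trimethylsilyloxy)cyclohexa-1,3-diene | C[Si](C)(C)OC1=CCCC(OCc2ccccc2)=C1 | intermediate (not isolated)
12 | 6-bromo-3-(benzyloxy)cyclohex-2-en-1-one (racemic) | O=C1C=C(OCc2ccccc2)CCC1Br | intermediate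
13 | methyl 2-{[4-(benzyloxy)-2-oxocyclohex-3-en-1-yl]oxy}-6-(2-butyl-1,3-dioxolan-2-yl)-4-methoxybenzoate (racemic) | COC(=O)c1c(OC2CCC(OCc3ccccc3)=CC2=O)cc(OC)cc1C1(CCCC)OCCO1 | intermediate
14 | methyl 2-{[4-(benzyloxy)-2-(tert-butyldimethylsilyloxy)cyclohexa-1,3-dien-1-yl]oxy}-6-(2-butyl-1,3-dioxolan-2-yl)-4-methoxybenzoate | COC(=O)c1c(OC2=C(O[Si](C)(C)C(C)(C)C)C=C(OCc3ccccc3)CC2)cc(OC)cc1C1(CCCC)OCCO1 | intermediate
15 | oct-2-ynoic acid | CCCCCC#CC(=O)O | starting material
16 | benzyl oct-2-ynoate | CCCCCC#CC(=O)OCc1ccccc1 | intermediate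
17 | benzyl 1-(benzyloxy)-4-[3-(2-butyl-1,3-dioxolan-2-yl)-5-methoxy-2-(methoxycarbonyl)phenoxy]-5-(tert-butyldimethylsilyloxy)-3-pentylbicyclo[2.2.2]octa-2,5-diene-2-carboxylate (racemic) | COC(=O)c1c(OC23CCC(OCc4ccccc4)(C=C2O[Si](C)(C)C(C)(C)C)C(C(=O)OCc2ccccc2)=C3CCCCC)cc(OC)cc1C1(CCCC)OCCO1 | intermediate (not isolated)
18 | benzyl 2-(benzyloxy)-5-[3-(2-butyl-1,3-dioxolan-2-yl)-5-methoxy-2-(methoxycarbonyl)phenoxy]-4-(tert-butyldimethylsilyloxy)-6-pentylbenzoate | CCCCCc1c(Oc2cc(OC)cc(C3(CCCC)OCCO3)c2C(=O)OC)c(O[Si](C)(C)C(C)(C)C)cc(OCc2ccccc2)c1C(=O)OCc1ccccc1 | intermediate (not isolated)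
19 | benzyl 2-(benzyloxy)-5-[3-(2-butyl-1,3-dioxolan-2-yl)-5-methoxy-2-(methoxycarbonyl)phenoxy]-4-hydroxy-6-pentylbenzoate | CCCCCc1c(Oc2cc(OC)cc(C3(CCCC)OCCO3)c2C(=O)OC)c(O)cc(OCc2ccccc2)c1C(=O)OCc1ccccc1 | intermediate
20 | 5-[3-(2-butyl-1,3-dioxolan-2-yl)-5-methoxy-2-(methoxycarbonyl)phenoxy]-2,4-dihydroxy-6-pentylbenzoic acid | CCCCCc1c(Oc2cc(OC)cc(C3(CCCC)OCCO3)c2C(=O)OC)c(O)cc(O)c1C(=O)O | intermediate
21 | 2,4-dihydroxy-5-[5-methoxy-2-(methoxycarbonyl)-3-pentanoylphenoxy]-6-pentylbenzoic acid | CCCCCc1c(Oc2cc(OC)cc(C(=O)CCCC)c2C(=O)OC)c(O)cc(O)c1C(=O)O | target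

Total step count: 13. Longest linear sequence: 10 steps (steps 1, 2, 3, 4, 5, 8, 9, 11, 12, 13).

Steps most likely to fail

Step 11. The cycloaddition may stall at the fully substituted, aryloxy-bearing diene terminus, so that thermal decomposition or desilylation of the diene wins over bond formation. The fallback changes the dienophile to a more electrophilic one and moves the carboxyl oxidation to a later stage. Diene 14 is heated with commercial oct-2-ynal (CCCCCC#CC=O) in toluene at 110–130 °C. This should give, through the bicyclic adduct 1-(benzyloxy)-4-[3-(2-butyl-1,3-dioxolan-2-yl)-5-methoxy-2-(methoxycarbonyl)phenoxy]-5-(tert-butyldimethylsilyloxy)-3-pentylbicyclo[2.2.2]octa-2,5-diene-2-carbaldehyde F1 and loss of ethylene, the aryl aldehyde 2-(benzyloxy)-5-[3-(2-butyl-1,3-dioxolan-2-yl)-5-methoxy-2-(methoxycarbonyl)phenoxy]-4-(tert-butyldimethylsilyloxy)-6-pentylbenzaldehyde F2. Bu4NF buffered with AcOH should then free the phenol to give 2-(benzyloxy)-5-[3-(2-butyl-1,3-dioxolan-2-yl)-5-methoxy-2-(methoxycarbonyl)phenoxy]-4-hydroxy-6-pentylbenzaldehyde F3. Pinnick oxidation (NaClO2, NaH2PO4, 2-methylbut-2-ene, t-BuOH/H2O) should give 2-(benzyloxy)-5-[3-(2-butyl-1,3-dioxolan-2-yl)-5-methoxy-2-(methoxycarbonyl)phenoxy]-4-hydroxy-6-pentylbenzoic acid F4. Hydrogenolysis of its single benzyl ether over Pd/C comes back to the route at 20.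

Step 8. Base-induced loss of HBr from 12, with aromatisation to a phenol, may outrun substitution by the hydrogen-bonded, weakly nucleophilic salicylate oxygen. The fallback forms the same C–O bond by redox condensation and sets out from 10. Its lithium enolate (LDA, THF, −78 °C) is hydroxylated with 2-(phenylsulfonyl)-3-phenyloxaziridine to give 3-(benzyloxy)-6-hydroxycyclohex-2-en-1-one F5 (racemic). Mitsunobu etherification of F5 with phenol 8 (PPh3, DIAD, toluene, 0 °C → rt) comes back to the route at 13.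

Step 5. The hemiketal of the ortho-acyl benzoate may be diverted into a phthalide pseudo ester with loss of methanol, or ketalisation of the twisted ketone may stay incomplete. The fallback gives up the dioxolane, masks the ketone in the flask as a second silyl enol ether, and sets out from 7.
- Alkylation of 7 with bromide 12 (K2CO3, DMF) should give methyl 2-{[4-(benzyloxy)-2-oxocyclohex-3-en-1-yl]oxy}-4-methoxy-6-pentanoylbenzoate F6 (racemic).
- Addition of LDA (2.4 equiv) to F6 and excess Me3SiCl in THF at −78 °C (internal quench) should give methyl 2-{[4-(benzyloxy)-2-(trimethylsilyloxy)cyclohexa-1,3-dien-1-yl]oxy}-4-methoxy-6-[(1Z)-1-(trimethylsilyloxy)pent-1-en-1-yl]benzoate F7.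
- Heating F7 with 16 as in step 11 should lead, through benzyl 1-(benzyloxy)-4-{5-methoxy-2-(methoxycarbonyl)-3-[(1Z)-1-(trimethylsilyloxy)pent-1-en-1-yl]phenoxy}-3-pentyl-5-(trimethylsilyloxy)bicyclo[2.2.2]octa-2,5-diene-2-carboxylate F8, to benzyl 2-(benzyloxy)-5-{5-methoxy-2-(methoxycarbonyl)-3-[(1Z)-1-(trimethylsilyloxy)pent-1-en-1-yl]phenoxy}-6-pentyl-4-(trimethylsilyloxy)benzoate F9.
- Brief treatment with 1 M HCl in THF at 0 °C removes both silyl groups to give benzyl 2-(benzyloxy)-4-hydroxy-5-[5-methoxy-2-(methoxycarbonyl)-3-pentanoylphenoxy]-6-pentylbenzoate F10.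
- Hydrogenolysis over Pd/C in EtOAc, stopped as soon as both benzyl groups are gone so that the hindered aryl ketone is spared, comes back to the route at 21.

Further compounds
F1 | step 11 | 1-(benzyloxy)-4-[3-(2-butyl-1,3-dioxolan-2-yl)-5-methoxy-2-(methoxycarbonyl)phenoxy]-5-(tert-butyldimethylsilyloxy)-3-pentylbicyclo[2.2.2]octa-2,5-diene-2-carbaldehyde (racemic) | COC(=O)c1c(OC23CCC(OCc4ccccc4)(C=C2O[Si](C)(C)C(C)(C)C)C(C=O)=C3CCCCC)cc(OC)cc1C1(CCCC)OCCO1
F2 | step 11 | 2-(benzyloxy)-5-[3-(2-butyl-1,3-dioxolan-2-yl)-5-methoxy-2-(methoxycarbonyl)phenoxy]-4-(tert-butyldimethylsilyloxy)-6-pentylbenzaldehyde | CCCCCc1c(Oc2cc(OC)cc(C3(CCCC)OCCO3)c2C(=O)OC)c(O[Si](C)(C)C(C)(C)C)cc(OCc2ccccc2)c1C=O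
F3 | step 11 | 2-(benzyloxy)-5-[3-(2-butyl-1,3-dioxolan-2-yl)-5-methoxy-2-(methoxycarbonyl)phenoxy]-4-hydroxy-6-pentylbenzaldehyde | CCCCCc1c(Oc2cc(OC)cc(C3(CCCC)OCCO3)c2C(=O)OC)c(O)cc(OCc2ccccc2)c1C=O
F4 | step 11 | 2-(benzyloxy)-5-[3-(2-butyl-1,3-dioxolan-2-yl)-5-methoxy-2-(methoxycarbonyl)phenoxy]-4-hydroxy-6-pentylbenzoic acid | CCCCCc1c(Oc2cc(OC)cc(C3(CCCC)OCCO3)c2C(=O)OC)c(O)cc(OCc2ccccc2)c1C(=O)O
F5 | step 8 | 3-(benzyloxy)-6-hydroxycyclohex-2-en-1-one (racemic) | O=C1C=C(OCc2ccccc2)CCC1O
F6 | step 5 | methyl 2-{[4-(benzyloxy)-2-oxocyclohex-3-en-1-yl]oxy}-4-methoxy-6-pentanoylbenzoate (racemic) | CCCCC(=O)c1cc(OC)cc(OC2CCC(OCc3ccccc3)=CC2=O)c1C(=O)OC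
F7 | step 5 | methyl 2-{[4-(benzyloxy)-2-(trimethylsilyloxy)cyclohexa-1,3-dien-1-yl]oxy}-4-methoxy-6-[(1Z)-1-(trimethylsilyloxy)pent-1-en-1-yl]benzoate | CCC/C=C(\O[Si](C)(C)C)c1cc(OC)cc(OC2=C(O[Si](C)(C)C)C=C(OCc3ccccc3)CC2)c1C(=O)OC
F8 | step 5 | benzyl 1-(benzyloxy)-4-{5-methoxy-2-(methoxycarbonyl)-3-[(1Z)-1-(trimethylsilyloxy)pent-1-en-1-yl]phenoxy}-3-pentyl-5-(trimethylsilyloxy)bicyclo[2.2.2]octa-2,5-diene-2-carboxylate (racemic) | CCC/C=C(\O[Si](C)(C)C)c1cc(OC)cc(OC23CCC(OCc4ccccc4)(C=C2O[Si](C)(C)C)C(C(=O)OCc2ccccc2)=C3CCCCC)c1C(=O)OC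
F9 | step 5 | benzyl 2-(benzyloxy)-5-{5-methoxy-2-(methoxycarbonyl)-3-[(1Z)-1-(trimethylsilyloxy)pent-1-en-1-yl]phenoxy}-6-pentyl-4-(trimethylsilyloxy)benzoate | CCC/C=C(\O[Si](C)(C)C)c1cc(OC)cc(Oc2c(O[Si](C)(C)C)cc(OCc3ccccc3)c(C(=O)OCc3ccccc3)c2CCCCC)c1C(=O)OC
F10 | step 5 | benzyl 2-(benzyloxy)-4-hydroxy-5-[5-methoxy-2-(methoxycarbonyl)-3-pentanoylphenoxy]-6-pentylbenzoate | CCCCCc1c(Oc2cc(OC)cc(C(=O)CCCC)c2C(=O)OC)c(O)cc(OCc2ccccc2)c1C(=O)OCc1ccccc1
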